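**Assumptions:** The SMILES corresponds to (3S), with E-configured C6=C7. Friedel–Crafts alkylation of catechol occurs para to one OH (C4 of catechol).

## Retrosynthetic overview
1. The (E)-styrene C6=C7 comes from a Heck coupling of a terminal alkene with 4-iodophenol. The last step removes the catechol acetates selectively.
2. The C4–C5 bond forms in a radical allylation. A primary C4 radical from the bromohydrin is trapped by allylstannane, leaving the C3 carbinol untouched.
3. The bromohydrin comes from enantioselective reduction of a bromomethyl ketone, which sets C3. That ketone comes from regioselective bromination of 4-(catechol)butan-2-one.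
4. The butanone comes from Friedel–Crafts conjugate alkylation of catechol with methyl vinyl ketone.
5. No rings are formed. Both arenes come from small commercial phenols, and the catechol is carried as its diacetate.

## Route

**Step 1**
Reactants: 1 (catechol, benzene-1,2-diol); 2 (methyl vinyl ketone, but-3-en-2-one)
Product: 3 (4-(3,4-dihydroxyphenyl)butan-2-one)
Conditions: catechol (3 equiv), Amberlyst-15, 1,2-dichloroethane, 60 °C
Reagents that add atoms: none
Why: Acid-promoted Friedel–Crafts conjugate alkylation occurs para to an OH, and excess catechol suppresses dialkylation. No stereocentre is formed.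

**Step 2**
Reactants: 3
Product: 4 (4-(3,4-diacetoxyphenyl)butan-2-one)
Conditions: Ac2O, pyridine, DMAP (cat.), CH2Cl2, 0 °C to rt
Reagents that add atoms: acetic anhydride, CC(=O)OC(C)=O
Why: O-Acetylation masks the oxidation- and bromination-prone catechol. The aryl acetates can later be removed selectively.

**Step 3**
Reactants: 4
Product: 5 (1-bromo-4-(3,4-diacetoxyphenyl)butan-2-one)
Conditions: Br2 (1.0 equiv), MeOH, 0–10 °C, then H2O quench
Reagents that add atoms: bromine, BrBr
Why: Methyl ketones brominate selectively at CH3 in MeOH (Gaudry–Marquet α-bromination), and the diacetate ring is not brominated. No stereocentre is formed.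

**Step 4**
Reactants: 5
Product: 6 ((R)-1-bromo-4-(3,4-diacetoxyphenyl)butan-2-ol)
Conditions: enantiopure Me-CBS (10 mol%, of the hand that delivers 6), BH3·SMe2 (0.7 equiv), THF, −20 °C
Reagents that add atoms: none (hydride only)
Why: Corey–Bakshi–Shibata reduction delivers hydride to one face of the ketone. It distinguishes the linear CH2CH2Ar arm from the CH2Br arm and sets the C3 stereocentre. It is named (R) here because CH2Br outranks CH2CH2Ar in CIP priority.

**Step 5 (key radical step)**
Reactants: 6
Product: 7 ((S)-1-(3,4-diacetoxyphenyl)hept-6-en-3-ol)
Conditions: allyltributylstannane (3 equiv), AIBN (0.2 equiv), benzene (0.05 M), 80 °C, then KF/silica work-up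
Reagents that add atoms: allyltributylstannane, C=CCC[Sn](CCCC)(CCCC)CCCC
Why: Keck radical allylation. Bu3Sn• abstracts Br to give a primary C4 radical. It adds to the allylstannane, and β-scission of the Sn–C bond releases Bu3Sn•, forming the C4–C5 bond. The free OH avoids a 1,2-acyloxy shift, and the carbinol carbon is not involved, so its configuration is retained. The descriptor changes from R to S only because the CIP priorities change.

**Step 6**
Reactants: 7
Product: 8 ((S)-3-acetoxy-1-(3,4-diacetoxyphenyl)hept-6-ene)
Conditions: Ac2O, pyridine, DMAP (cat.), CH2Cl2, rt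
Reagents that add atoms: acetic anhydride, CC(=O)OC(C)=O
Why: O-Acylation proceeds with retention at C3 and installs the target acetate.

**Step 7**
Reactants: 8; 9 (4-iodophenol)
Product: 10 ((S,E)-triacetate-protected styryl phenol)
Conditions: Pd(OAc)2 (5 mol%), P(o-tol)3, Et3N, MeCN, 80 °C
Reagents that add atoms: none (the aryl group comes from 9)
Why: Mizoroki–Heck reaction. Syn-carbopalladation at the terminal CH2 followed by syn β-hydride elimination gives the E-styrene. The C3 stereocentre is remote and untouched. Partial aryl-acetate loss here is harmless because step 8 removes those groups anyway.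

**Step 8**
Reactants: 10
Product: 11 (target)
Conditions: NH4OAc (10 equiv), MeOH/H2O 4:1, rt, under Ar
Reagents that add atoms: none
Why: Aryl acetates have phenoxide leaving groups and are cleaved much faster than the secondary alkyl acetate under this mild ammonolysis. The C3 acetate and the alkene survive.

## Compound list
1 | catechol | Oc1ccccc1O | starting material
2 | methyl vinyl ketone | C=CC(C)=O | starting material
3 | 4-(3,4-dihydroxyphenyl)butan-2-one | CC(=O)CCc1ccc(O)c(O)c1 | intermediate
4 | 4-(3,4-diacetoxyphenyl)butan-2-one | CC(=O)CCc1ccc(OC(C)=O)c(OC(C)=O)c1 | intermediate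
5 | 1-bromo-4-(3,4-diacetoxyphenyl)butan-2-one | BrCC(=O)CCc1ccc(OC(C)=O)c(OC(C)=O)c1 | intermediate
6 | (R)-1-bromo-4-(3,4-diacetoxyphenyl)butan-2-ol | BrC[C@H](O)CCc1ccc(OC(C)=O)c(OC(C)=O)c1 | intermediate
7 | (S)-1-(3,4-diacetoxyphenyl)hept-6-en-3-ol | C=CCC[C@H](O)CCc1ccc(OC(C)=O)c(OC(C)=O)c1 | intermediate
8 | (S)-3-acetoxy-1-(3,4-diacetoxyphenyl)hept-6-ene | C=CCC[C@H](OC(C)=O)CCc1ccc(OC(C)=O)c(OC(C)=O)c1 | intermediate
9 | 4-iodophenol | Oc1ccc(I)cc1 | starting material
10 | (S,E)-3-acetoxy-1-(3,4-diacetoxyphenyl)-7-(4-hydroxyphenyl)hept-6-ene | CC(=O)O[C@@H](CC/C=C/c1ccc(O)cc1)CCc1ccc(OC(C)=O)c(OC(C)=O)c1 | intermediate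
11 | target | CC(=O)O[C@@H](CC/C=C/c1ccc(O)cc1)CCc1ccc(O)c(O)c1 | target

## Totals
Total steps: 8. Longest linear sequence: 8 (catechol → 3 → 4 → 5 → 6 → 7 → 8 → 10 → 11).

## Three steps most likely to fail
1. **Step 1 (Friedel–Crafts of catechol with MVK):** Yield and regioselectivity are uncertain, and MVK polymerisation competes.
   Fallback: make the phenol analogue (phenol + MVK) and carry its acetate through steps 3–6. Then install the second OH on the mono-phenol alkene before the Heck, by IBX ortho-oxygenation followed by Na2S2O4 reduction.
2. **Step 4 (CBS reduction of a dialkyl bromomethyl ketone):** The two ketone substituents are sterically similar, so ee may be modest.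
   Fallback: biocatalytic reduction of 5 with an (R)-selective ketoreductase. Use a hydrolysis-resistant catechol protecting group such as a pivalate, since aryl acetates are labile in aqueous buffer.
3. **Step 5 (Keck allylation of a primary bromide bearing a free β-OH):** Conversion may be incomplete or tin removal difficult.
   Fallback: close 6 to the terminal epoxide with K2CO3 and open it ionically with allylMgBr/CuI at the terminal carbon. This gives 7 with C3 untouched, and the radical step is replaced by an organocopper opening.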